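## Structural features

The target 46 is a C1–C29 chain (C1 = NCH2, C29 = terminal CH2) that threads two 2,6-cis oxanes, ring B (O, C12–C16) and ring A (O, C18–C22), joined through the C17 methylene; its configuration is 2S,4R,10R,12S,13R,15S,16R,18S,20S,22R,23S. Ring B holds four stereocentres: C12 and C16 are cis, C15 carries an equatorial methyl next to C16, and C13 is a tertiary alcohol (axial methyl, equatorial hydroxyl) trans to the C11 chain on C12. Ring A is all-cis (C18, C20-OMe, C22), and C22 stands next to the methyl-bearing C23. West of ring B lie the isolated allylic centre C10, the (6E,8E)-diene with the C7 methyl, and the anti C2/C4 diol whose O4 is a primary carbamate, O2 is free and N1 carries a 2-methoxyacryloyl group; east of ring A lies the (24E,26E)-triene ending in a vinyl group. The fragile groups are the 2-methoxyacrylamide (acid-labile enol ether and acceptor), both polyenes (acid, oxidants, metathesis catalysts), the carbamate next to a free hydroxyl (acyl shift under base) and the tertiary C13 alcohol (ionisation in strong acid). The real difficulty is the C13 quaternary carbinol in the right relation to C12 and C16, the remote C10 centre, and a late assembly that must tolerate unprotected polar groups. Two features are exploited. The C15/C16 pair of ring B and the C23/C22 pair of ring A are the same methyl/oxygen stereodiad, so one building block serves both rings. And O16 can carry an (E)-β-alkoxyacrylate whose β-carbon is C12, five atoms from a C13 methyl ketone, so that a C13 ketyl closes ring B through the C12–C13 bond and sets C12 and C13 together.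

## Logic of the disconnections

46 is cut at the C7–C8 single bond inside the diene into 31 and 45. Both alkene geometries are then fixed before the union, and the union is an sp2–sp2 coupling that needs no protecting group. The forward step must work at room temperature with a free carbamate, two free hydroxyls, an enol-ether amide and a triene.

45 is cut at the amide N–C bond into 41 and 43, and 41 is traced through 40 and 39 to 38 by cutting the C7–I bond and then the C6=C7 bond. The acid-labile acyl group enters last on this fragment, and the trisubstituted alkene comes from a terminal vinyl group. The forward steps must place boron, then iodine, trans to C5 and must acylate nitrogen in the presence of O2–H.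

38 is cut at the carbamate C–O bond to 36 and then at C4–C5 into 35 and 4; 35 goes back through 34 and 33 to 32. C2 comes from the chiral pool and O2 stays silylated until O4 is carbamoylated, which solves the differentiation of the two hydroxyls. The allylation must set C4 under reagent control (1,3-anti).

31 is cut at C27–C28 to 30, at C26=C27 to 29, at the C8–B bond to 28, and at C24=C25 to 27, which derives from 26 and 25. The triene is thus built outward from a C24 aldehyde in three carbon–carbon bond formations that use only commercial reagents. Each must be E-selective, and the borylation must leave the enal alone.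

25 is cut at the C10–CH3 bond (SN2′ sense) to 24, which comes from 23, 22 and, through the C9=C10 bond, from 20. This turns the ester carbon C10 into the methyl-bearing centre with its vinyl group. The forward step needs catalyst control over a centre that is 1,3 to C12.

20 is cut at the O20–CH3 bond to 19, and 19 at the O22–C18 and C18–C19 bonds into 17 and 5. Ring A and two stereocentres (C18, C20) arise in one union, while C22 and C23 arrive ready-made. The forward step is strongly acidic and must spare the silyl ether, the ester and the tertiary alcohol.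

17 is cut at its aldehyde (C18=O from the allyl group) to 15, and 15 at the C12–C13 bond to 14. This is the ring-B disconnection: one bond, one ring, two stereocentres. It demands a reductant that makes the C13 ketyl without touching the allyl group, and a chelated chair for selectivity.

14 is traced to 13 (ketone unmasked), 13 is cut at the vinyl ether O16–C bond into 11 and 12, 11 at C13–C14 into 8 and 9, and 8 goes back through 6 to 5. The acyl anion equivalent brings in the methyl ketone; O16 needs protection only while the organolithium is present.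

5 is cut at the C16–C17 bond (equally the C21–C22 bond of ring A) into 3 and 4, and 3 goes back through 2 to 1. The shared building block 5 carries a TBDPS ether so that the same compound survives the acid of the ring-A union and is easily unmasked on the ring-B path.

## Other disconnections considered

Alternative 1: The C14–C24 backbone is cut at both bonds to one carbon, which becomes a dithiane. Read with the numbering used here, product A1 carries the dithiane at C20 and its free hydroxyl at C18, so the bonds formed are C20–C21 and C19–C20 and silicon travels to O22; a reading that puts the dithiane at C18 does not fit A1. In the forward step, lithiated A2 would open epoxide A4 at C21, a 1,4-Brook shift triggered by HMPA would move silicon to O22 and regenerate the carbanion, and this would open epoxide A3 at C19 to give A1. In its favour: three components join in one flask, every stereocentre comes from a pre-made epoxide so no new selectivity is needed, and C20 arrives as a masked ketone. On convergence and on stereochemical certainty of the union this is the better of the two plans. Against it here: the step closes no ring and does nothing for C12 or C13. Ring A still needs dithiane removal, ketalisation or reduction and O-methylation, and ring B still needs a separate C12–C13 bond construction. Three different silyl groups and a PMB ether must be told apart, and HMPA is required. Mechanistically it is an anion relay (polar), the chosen step a radical cyclisation. In step economy the backbone is shorter, but the two ring closures and the quaternary carbinol add back more steps than are saved.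

Alternative 2: Ring B is cut at O–C16. Furyl carbinol A6 would be oxidised with NBS in buffered aqueous THF and the C12 hydroxyl would close on C16 to give the pyranone hemiketal A5 (Achmatowicz rearrangement). In its favour: furans are cheap, the ring expansion runs in water and air, and the enone offers handles at C13, C14 and C15. In operational simplicity it is the better plan, since no air-sensitive lanthanide is needed; in reliability of ring formation the two are equal. Against it here: A5 lacks both ring methyl groups and has no fixed C16 configuration. The C15 methyl (conjugate addition), the C16 hydrogen (ionic reduction) and the C13 methyl (addition to the ketone, where equatorial attack would give the wrong, axial alcohol) must each be added under substrate control. The key step itself leaves no permanent stereocentre, where the ketyl cyclisation sets two. NBS would also not tolerate the allyl group needed for ring A, so the C17–C18 unit must be carried as a protected alcohol. About four to five extra steps on the ring are expected.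

Alternative 3: Ring A is cut at C21–C22 and O–C18. Aldehyde A8 and the 2-silyloxydiene A9, which already carries ring B, would combine in an endo hetero-Diels–Alder reaction under a chiral tridentate Schiff-base chromium chloride catalyst (trivalent chromium) to give A7. This competes with the Prins union of step 11, not with the ketyl cyclisation, and could follow it. In its favour: it also forms one ring and two stereocentres (C18, C22) in a convergent step, so on bond and stereocentre count it is the equal of the Prins step. On mildness it is the better one: no strong acid, no oxonia-Cope scrambling, and catalyst control of C22. Against it here: A9 needs three extra steps from the ring-B aldehyde (enone, silyl enol ether) and a silyl group on O13. A8 is an epimerisable α-methyl aldehyde whose own stereocentre may be mismatched with the catalyst. C20 then needs desilylation, reduction and methylation, where the Prins route needs only methylation. The balance is about three more steps for a milder union; a variant with the roles of the partners exchanged is kept as the fallback for step 11.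

Key step: step 9

Remarks on the chemistry (assumptions):
- The sense of induction of the copper/Taniaphos catalyst in step 16 is assigned by analogy with simple (E)-allylic bromides; the antipodal ligand would be used if a model bromide shows the opposite sense.
- Both B-methoxydiisopinocampheylboranes, ethyl (S)-4-chloro-3-hydroxybutanoate, methyl 2-methoxyacrylate, the vinyl- and isopropenylboronic pinacol esters and 2-(triphenylphosphoranylidene)propanal are taken as commercial.
- Compounds 14 and 15 map atom for atom onto C10–C18 of 46 with the required configurations; their skeletons are used unchanged.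

## Route

Step 1
Reactants: 1 methyl (S)-3-hydroxy-2-methylpropanoate
Product: 2 methyl (S)-3-[(tert-butyldiphenylsilyl)oxy]-2-methylpropanoate
Conditions: TBDPSCl, imidazole, CH2Cl2, 0 °C to rt
Reagents that add atoms: tert-butyl(chloro)diphenylsilane, CC(C)(C)[Si](Cl)(c1ccccc1)c1ccccc1
Why: Silylation of the primary alcohol; TBDPS is chosen because the same ether must later survive trifluoroacetic acid in step 11.

Step 2
Reactants: 2 methyl (S)-3-[(tert-butyldiphenylsilyl)oxy]-2-methylpropanoate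
Product: 3 (S)-3-[(tert-butyldiphenylsilyl)oxy]-2-methylpropanal
Conditions: i-Bu2AlH (1.05 equiv), CH2Cl2, −78 °C; MeOH, aq. KNaC4H4O6
Reagents that add atoms: none
Why: Partial ester reduction through the aluminium hemiacetal that is stable at −78 °C; the aldehyde is used at once so that the α-stereocentre does not epimerise.

Step 3
Reactants: 3 (S)-3-[(tert-butyldiphenylsilyl)oxy]-2-methylpropanal; 4 allylmagnesium bromide (C3H5MgBr)
Product: 5 (2S,3R)-1-[(tert-butyldiphenylsilyl)oxy]-2-methylhex-5-en-3-ol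
Conditions: (+)-Ipc2BOMe and 4, Et2O, −78 °C to rt; then 3, −78 °C; NaOH, H2O2, rt
Reagents that add atoms: none
Why: Brown allylation; the (+)-borane (from (−)-α-pinene) should deliver allyl to the Re face through a chair-like six-membered transition state, setting the 3R carbinol (later C16 and C22) anti to the methyl group under reagent control against the small intrinsic bias of the α-methyl aldehyde.

Step 4
Reactants: 5 (2S,3R)-1-[(tert-butyldiphenylsilyl)oxy]-2-methylhex-5-en-3-ol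
Product: 6 (2S,3R)-2-methylhex-5-ene-1,3-diol
Conditions: TBAF, THF, rt
Reagents that add atoms: none
Why: Fluoride cleavage of the silyl ether frees the C14 hydroxyl for activation; the portion of 5 kept for ring A is not touched.

Step 5
Reactants: 6 (2S,3R)-2-methylhex-5-ene-1,3-diol
Product: 8 triethyl{[(4R,5R)-6-iodo-5-methylhex-1-en-4-yl]oxy}silane, via iodo alcohol 7 (not isolated)
Conditions: I2, PPh3, imidazole, CH2Cl2, 0 °C; then Et3SiCl, rt
Reagents that add atoms: iodine, II; chlorotriethylsilane, CC[Si](Cl)(CC)CC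
Why: Appel-type iodination should select the primary over the hindered secondary hydroxyl; silylation in the same flask masks O16 against the organolithium of step 6.

Step 6
Reactants: 8 triethyl{[(4R,5R)-6-iodo-5-methylhex-1-en-4-yl]oxy}silane; 9 2-methyl-1,3-dithiane
Product: 11 (2S,3R)-2-methyl-1-(2-methyl-1,3-dithian-2-yl)hex-5-en-3-ol, via silyl ether 10 (not isolated)
Conditions: 9, n-BuLi, THF, −25 °C; 8, DMPU, −78 to −20 °C; then 1 M HCl, MeOH, rt
Reagents that add atoms: none
Why: Corey–Seebach alkylation (SN2 at the primary iodide C14) brings in C13 and its methyl as a masked ketone; the acidic work-up removes the triethylsilyl group while the dithiane survives.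

Step 7
Reactants: 11 (2S,3R)-2-methyl-1-(2-methyl-1,3-dithian-2-yl)hex-5-en-3-ol; 12 ethyl propiolate
Product: 13 ethyl (2E)-3-{[(4R,5S)-5-methyl-6-(2-methyl-1,3-dithian-2-yl)hex-1-en-4-yl]oxy}prop-2-enoate
Conditions: N-methylmorpholine, CH2Cl2, rt
Reagents that add atoms: none
Why: Amine-catalysed oxa-Michael addition of the secondary alcohol to the ynoate; the E-configured β-alkoxyacrylate is the expected product and is the geometry the key step needs.

Step 8
Reactants: 13 ethyl (2E)-3-{[(4R,5S)-5-methyl-6-(2-methyl-1,3-dithian-2-yl)hex-1-en-4-yl]oxy}prop-2-enoate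
Product: 14 ethyl (2E)-3-{[(4R,5S)-5-methyl-7-oxooct-1-en-4-yl]oxy}prop-2-enoate
Conditions: MeI, CaCO3, MeCN/H2O (9:1), 45 °C
Reagents that add atoms: water, O
Why: Alkylative hydrolysis of the dithiane (S-methylation, then hydrolysis of the thionium ion); the non-oxidative conditions should spare the terminal alkene and the alkoxyacrylate.

Step 9
Reactants: 14 ethyl (2E)-3-{[(4R,5S)-5-methyl-7-oxooct-1-en-4-yl]oxy}prop-2-enoate
Product: 15 ethyl 2-[(2S,3R,5S,6R)-3-hydroxy-3,5-dimethyl-6-(prop-2-en-1-yl)oxan-2-yl]acetate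
Conditions: SmI2 (2.5 equiv), MeOH (3 equiv), THF, 0 °C
Reagents that add atoms: none
Why: SmI2 (divalent samarium) should transfer one electron to the C13 ketone to give a ketyl bound to trivalent samarium, which also binds the ester carbonyl of the acrylate. The ketyl carbon then adds to C12, the β-carbon of the (E)-β-alkoxyacrylate, in a 6-exo-trig closure of ring B that forms the C12–C13 bond; a second electron reduces the α-ester radical to a samarium enolate, which methanol protonates. The closest known reaction type is the SmI2-induced reductive cyclisation of aldehydes and methyl ketones onto tethered β-alkoxyacrylates, which gives 2,6-cis-2,3-trans-3-hydroxyoxanes. C12 is controlled by the chair transition state in which the C16 allyl group, the C15 methyl group and the acrylate arm are all equatorial, so H12 and H16 end up cis-diaxial (2,6-cis). C13 is controlled by the samarium bridge, which holds the ketyl oxygen equatorial and gauche to the acrylate and so forces the methyl group axial, giving the hydroxyl trans to the C11 chain. The step needs diastereoselection at both new centres relative to C16 and chemoselection for the acrylate over the allyl group. The E-geometry, the chelate and the equatorial C15/C16 substituents secure the first; the unactivated alkene is too slow an acceptor to compete, which secures the second. Methanol is present from the start so that the enolate is quenched before it can undergo retro-Michael opening, and the trans arrangement of hydroxyl and ester arm is expected to disfavour lactonisation.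

Step 10
Reactants: 15 ethyl 2-[(2S,3R,5S,6R)-3-hydroxy-3,5-dimethyl-6-(prop-2-en-1-yl)oxan-2-yl]acetate
Product: 17 ethyl 2-[(2S,3R,5S,6R)-3-hydroxy-3,5-dimethyl-6-(2-oxoethyl)oxan-2-yl]acetate, via ozonide 16 (not isolated)
Conditions: O3, CH2Cl2, −78 °C; then PPh3, −78 °C to rt
Reagents that add atoms: ozone, [O-][O+]=O
Why: Ozonolysis of the only alkene with reductive work-up gives the C18 aldehyde; it is a β-alkoxy aldehyde and is taken on without chromatography.

Step 11
Reactants: 17 ethyl 2-[(2S,3R,5S,6R)-3-hydroxy-3,5-dimethyl-6-(2-oxoethyl)oxan-2-yl]acetate; 5 (2S,3R)-1-[(tert-butyldiphenylsilyl)oxy]-2-methylhex-5-en-3-ol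
Product: 19 ethyl 2-[(2S,3R,5S,6R)-6-{[(2S,4S,6R)-6-{(2S)-1-[(tert-butyldiphenylsilyl)oxy]propan-2-yl}-4-hydroxyoxan-2-yl]methyl}-3-hydroxy-3,5-dimethyloxan-2-yl]acetate, via trifluoroacetate 18 (not isolated)
Conditions: CF3CO2H (20 equiv), CH2Cl2, 0 °C to rt; evaporate; then K2CO3, EtOH, rt
Reagents that add atoms: trifluoroacetic acid, OC(=O)C(F)(F)F
Why: Prins cyclisation: condensation gives the (E)-oxocarbenium ion at C18, the C19=C20 alkene attacks it through a chair with the C17 and C23 arms equatorial (ring A closed endo), and trifluoroacetate captures the C20 cation equatorially, so C18 and C20 are set all-cis to the C22 centre brought in by 5. Ethanolysis frees O20–H without exchanging the ethyl ester.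

Step 12
Reactants: 19 ethyl 2-[(2S,3R,5S,6R)-6-{[(2S,4S,6R)-6-{(2S)-1-[(tert-butyldiphenylsilyl)oxy]propan-2-yl}-4-hydroxyoxan-2-yl]methyl}-3-hydroxy-3,5-dimethyloxan-2-yl]acetate
Product: 20 ethyl 2-[(2S,3R,5S,6R)-6-{[(2S,4S,6R)-6-{(2S)-1-[(tert-butyldiphenylsilyl)oxy]propan-2-yl}-4-methoxyoxan-2-yl]methyl}-3-hydroxy-3,5-dimethyloxan-2-yl]acetate
Conditions: Me3OBF4, 1,8-bis(dimethylamino)naphthalene, 4 Å sieves, CH2Cl2, 0 °C to rt
Reagents that add atoms: trimethyloxonium tetrafluoroborate, C[O+](C)C.F[B-](F)(F)F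
Why: O-Methylation under non-basic conditions, which avoids retro-oxa-Michael opening of the β-alkoxy ester; the equatorial secondary O20–H should react well before the hindered tertiary O13–H.

Step 13
Reactants: 20 ethyl 2-[(2S,3R,5S,6R)-6-{[(2S,4S,6R)-6-{(2S)-1-[(tert-butyldiphenylsilyl)oxy]propan-2-yl}-4-methoxyoxan-2-yl]methyl}-3-hydroxy-3,5-dimethyloxan-2-yl]acetate
Product: 22 ethyl (2E)-4-[(2S,3R,5S,6R)-6-{[(2S,4S,6R)-6-{(2S)-1-[(tert-butyldiphenylsilyl)oxy]propan-2-yl}-4-methoxyoxan-2-yl]methyl}-3-hydroxy-3,5-dimethyloxan-2-yl]but-2-enoate, via aldehyde 21 (not isolated)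
Conditions: i-Bu2AlH (2.2 equiv), CH2Cl2, −78 °C; aq. KNaC4H4O6; crude, Ph3P=CHCO2Et, toluene, 50 °C
Reagents that add atoms: ethyl (triphenylphosphoranylidene)acetate, CCOC(=O)C=P(c1ccccc1)(c1ccccc1)c1ccccc1
Why: Partial reduction to the C10 aldehyde (which may rest as its lactol with O13–H) followed by Wittig olefination with a stabilised ylide, expected to be E-selective; the neutral conditions keep O13–H from adding back to the enoate.

Step 14
Reactants: 22 ethyl (2E)-4-[(2S,3R,5S,6R)-6-{[(2S,4S,6R)-6-{(2S)-1-[(tert-butyldiphenylsilyl)oxy]propan-2-yl}-4-methoxyoxan-2-yl]methyl}-3-hydroxy-3,5-dimethyloxan-2-yl]but-2-enoate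
Product: 23 (2S,3R,5S,6R)-6-{[(2S,4S,6R)-6-{(2S)-1-[(tert-butyldiphenylsilyl)oxy]propan-2-yl}-4-methoxyoxan-2-yl]methyl}-2-[(2E)-4-hydroxybut-2-en-1-yl]-3,5-dimethyloxan-3-ol
Conditions: i-Bu2AlH (3.5 equiv), CH2Cl2, −78 to −40 °C
Reagents that add atoms: none
Why: 1,2-Reduction of the enoate to the (E)-allylic alcohol; no conjugate reduction is expected with this hydride at low temperature.

Step 15
Reactants: 23 (2S,3R,5S,6R)-6-{[(2S,4S,6R)-6-{(2S)-1-[(tert-butyldiphenylsilyl)oxy]propan-2-yl}-4-methoxyoxan-2-yl]methyl}-2-[(2E)-4-hydroxybut-2-en-1-yl]-3,5-dimethyloxan-3-ol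
Product: 24 (2S,3R,5S,6R)-2-[(2E)-4-bromobut-2-en-1-yl]-6-{[(2S,4S,6R)-6-{(2S)-1-[(tert-butyldiphenylsilyl)oxy]propan-2-yl}-4-methoxyoxan-2-yl]methyl}-3,5-dimethyloxan-3-ol
Conditions: CBr4, PPh3, CH2Cl2, −20 °C
Reagents that add atoms: carbon tetrabromide, BrC(Br)(Br)Br
Why: Appel bromination of the primary allylic alcohol; at low temperature no allylic transposition is expected and the tertiary alcohol should not react.

Step 16
Reactants: 24 (2S,3R,5S,6R)-2-[(2E)-4-bromobut-2-en-1-yl]-6-{[(2S,4S,6R)-6-{(2S)-1-[(tert-butyldiphenylsilyl)oxy]propan-2-yl}-4-methoxyoxan-2-yl]methyl}-3,5-dimethyloxan-3-ol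
Product: 25 (2S,3R,5S,6R)-6-{[(2S,4S,6R)-6-{(2S)-1-[(tert-butyldiphenylsilyl)oxy]propan-2-yl}-4-methoxyoxan-2-yl]methyl}-3,5-dimethyl-2-[(2R)-2-methylbut-3-en-1-yl]oxan-3-ol
Conditions: CuBr·SMe2 (5 mol%), (R,R)-Taniaphos [1-{(dimethylamino)[2-(diphenylphosphino)phenyl]methyl}-2-(diphenylphosphino)ferrocene] (6 mol%), MeMgBr (2.4 equiv), CH2Cl2, −78 °C
Reagents that add atoms: methylmagnesium bromide, C[Mg]Br
Why: Copper-catalysed asymmetric allylic alkylation: the chiral methylcopper species (monovalent copper) adds to C10 in the SN2′ sense through an allyl complex of trivalent copper and reductive elimination, the ligand selecting the face that gives 10R; the first equivalent of Grignard reagent only deprotonates O13–H.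

Step 17
Reactants: 25 (2S,3R,5S,6R)-6-{[(2S,4S,6R)-6-{(2S)-1-[(tert-butyldiphenylsilyl)oxy]propan-2-yl}-4-methoxyoxan-2-yl]methyl}-3,5-dimethyl-2-[(2R)-2-methylbut-3-en-1-yl]oxan-3-ol
Product: 26 (2S,3R,5S,6R)-6-{[(2S,4S,6R)-6-[(2S)-1-hydroxypropan-2-yl]-4-methoxyoxan-2-yl]methyl}-3,5-dimethyl-2-[(2R)-2-methylbut-3-en-1-yl]oxan-3-ol
Conditions: TBAF, AcOH, THF, rt
Reagents that add atoms: none
Why: Buffered fluoride desilylation frees the C24 hydroxyl; nothing else in 25 is sensitive to fluoride.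

Step 18
Reactants: 26 (2S,3R,5S,6R)-6-{[(2S,4S,6R)-6-[(2S)-1-hydroxypropan-2-yl]-4-methoxyoxan-2-yl]methyl}-3,5-dimethyl-2-[(2R)-2-methylbut-3-en-1-yl]oxan-3-ol
Product: 27 (2S,3R,5S,6R)-6-{[(2S,4S,6R)-4-methoxy-6-[(2R)-1-oxopropan-2-yl]oxan-2-yl]methyl}-3,5-dimethyl-2-[(2R)-2-methylbut-3-en-1-yl]oxan-3-ol
Conditions: Dess–Martin periodinane, NaHCO3, CH2Cl2, 0 °C
Reagents that add atoms: none
Why: Buffered Dess–Martin oxidation of the only primary alcohol; the tertiary alcohol cannot be oxidised and the mild conditions should keep the α-methyl, β-alkoxy aldehyde from epimerising (the descriptor at C23 changes by priority only).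

Step 19
Reactants: 27 (2S,3R,5S,6R)-6-{[(2S,4S,6R)-4-methoxy-6-[(2R)-1-oxopropan-2-yl]oxan-2-yl]methyl}-3,5-dimethyl-2-[(2R)-2-methylbut-3-en-1-yl]oxan-3-ol
Product: 28 (2S,3R,5S,6R)-6-{[(2S,4S,6R)-4-methoxy-6-[(2S,3E)-4-methyl-5-oxopent-3-en-2-yl]oxan-2-yl]methyl}-3,5-dimethyl-2-[(2R)-2-methylbut-3-en-1-yl]oxan-3-ol
Conditions: Ph3P=C(CH3)CHO, toluene, 80 °C
Reagents that add atoms: 2-(triphenylphosphoranylidene)propanal, CC(C=O)=P(c1ccccc1)(c1ccccc1)c1ccccc1
Why: Wittig reaction with a stabilised ylide should give the (E)-2-methyl enal (C24=C25) directly; the product enal is a poorer electrophile than 27, so double olefination is not expected.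

Step 20
Reactants: 28 (2S,3R,5S,6R)-6-{[(2S,4S,6R)-4-methoxy-6-[(2S,3E)-4-methyl-5-oxopent-3-en-2-yl]oxan-2-yl]methyl}-3,5-dimethyl-2-[(2R)-2-methylbut-3-en-1-yl]oxan-3-ol
Product: 29 (2S,3R,5S,6R)-6-{[(2S,4S,6R)-4-methoxy-6-[(2S,3E)-4-methyl-5-oxopent-3-en-2-yl]oxan-2-yl]methyl}-3,5-dimethyl-2-[(2R,3E)-2-methyl-4-(4,4,5,5-tetramethyl-1,3,2-dioxaborolan-2-yl)but-3-en-1-yl]oxan-3-ol
Conditions: vinylboronic acid pinacol ester (5 equiv), second-generation Hoveyda–Grubbs catalyst [RuCl2(H2IMes)(=CH-C6H4-2-O-i-Pr)] (10 mol%), CH2Cl2, 40 °C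
Reagents that add atoms: 4,4,5,5-tetramethyl-2-vinyl-1,3,2-dioxaborolane, C=CB1OC(C)(C)C(C)(C)O1
Why: Olefin cross-metathesis of the only terminal alkene with the vinylboronate, expected to give the (E)-alkenylboronate; the trisubstituted, electron-poor enal alkene should not take part.

Step 21
Reactants: 29 (2S,3R,5S,6R)-6-{[(2S,4S,6R)-4-methoxy-6-[(2S,3E)-4-methyl-5-oxopent-3-en-2-yl]oxan-2-yl]methyl}-3,5-dimethyl-2-[(2R,3E)-2-methyl-4-(4,4,5,5-tetramethyl-1,3,2-dioxaborolan-2-yl)but-3-en-1-yl]oxan-3-ol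
Product: 30 (2S,3R,5S,6R)-6-{[(2S,4S,6R)-6-[(2S,3E,5E)-6-iodo-4-methylhexa-3,5-dien-2-yl]-4-methoxyoxan-2-yl]methyl}-3,5-dimethyl-2-[(2R,3E)-2-methyl-4-(4,4,5,5-tetramethyl-1,3,2-dioxaborolan-2-yl)but-3-en-1-yl]oxan-3-ol
Conditions: CrCl2 (8 equiv), CHI3 (3 equiv), THF/1,4-dioxane (1:6), 0 °C to rt
Reagents that add atoms: iodoform, IC(I)I
Why: Takai iodo-olefination: the geminal dichromium reagent from CHI3 and CrCl2 (divalent chromium) adds to the enal and anti-periplanar elimination should give the (E)-iodoalkene C26=C27; the boronate and the free hydroxyl are inert to the reagent.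

Step 22
Reactants: 30 (2S,3R,5S,6R)-6-{[(2S,4S,6R)-6-[(2S,3E,5E)-6-iodo-4-methylhexa-3,5-dien-2-yl]-4-methoxyoxan-2-yl]methyl}-3,5-dimethyl-2-[(2R,3E)-2-methyl-4-(4,4,5,5-tetramethyl-1,3,2-dioxaborolan-2-yl)but-3-en-1-yl]oxan-3-ol
Product: 31 (2S,3R,5S,6R)-6-{[(2S,4S,6R)-4-methoxy-6-[(2S,3E,5E)-4-methylocta-3,5,7-trien-2-yl]oxan-2-yl]methyl}-3,5-dimethyl-2-[(2R,3E)-2-methyl-4-(4,4,5,5-tetramethyl-1,3,2-dioxaborolan-2-yl)but-3-en-1-yl]oxan-3-ol
Conditions: Bu3SnCH=CH2, Pd2(dba)3 (5 mol%), Ph3As (20 mol%), DMF, rt, dark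
Reagents that add atoms: tributyl(vinyl)stannane, C=C[Sn](CCCC)(CCCC)CCCC
Why: Stille coupling with retention at both partners completes the triene; with no base present the pinacol boronate cannot transmetalate, so it is carried through unchanged for step 33.

Step 23
Reactants: 32 ethyl (S)-4-chloro-3-hydroxybutanoate
Product: 33 ethyl (S)-4-azido-3-hydroxybutanoate
Conditions: NaN3, DMF, 80 °C
Reagents that add atoms: sodium azide, [Na+].[N-]=[N+]=[N-]
Why: SN2 displacement of the primary chloride (direct or through the transient epoxide, both leaving C2 unchanged) installs N1 as an azide; the azide is kept in solution and not distilled.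

Step 24
Reactants: 33 ethyl (S)-4-azido-3-hydroxybutanoate
Product: 34 ethyl (S)-4-azido-3-[(tert-butyldimethylsilyl)oxy]butanoate
Conditions: TBSCl, imidazole, DMF, rt
Reagents that add atoms: tert-butyl(chloro)dimethylsilane, CC(C)(C)[Si](C)(C)Cl
Why: Silylation of O2 keeps this hydroxyl apart from O4, which is carbamoylated in step 27.

Step 25
Reactants: 34 ethyl (S)-4-azido-3-[(tert-butyldimethylsilyl)oxy]butanoate
Product: 35 (S)-4-azido-3-[(tert-butyldimethylsilyl)oxy]butanal
Conditions: i-Bu2AlH (1.1 equiv), CH2Cl2, −78 °C; aq. KNaC4H4O6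
Reagents that add atoms: none
Why: Partial ester reduction at −78 °C, at which temperature alkyl azides are not reduced by this hydride.

Step 26
Reactants: 35 (S)-4-azido-3-[(tert-butyldimethylsilyl)oxy]butanal; 4 allylmagnesium bromide (C3H5MgBr)
Product: 36 (2S,4R)-1-azido-2-[(tert-butyldimethylsilyl)oxy]hept-6-en-4-ol
Conditions: (+)-Ipc2BOMe and 4, Et2O, −78 °C to rt; then 35, −78 °C; NaOH, H2O2, rt
Reagents that add atoms: none
Why: Brown allylation with the same (+)-borane as in step 3; reagent-controlled Re-face attack should set 4R (1,3-anti to C2), since a β-silyloxy group exerts little bias of its own.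

Step 27
Reactants: 36 (2S,4R)-1-azido-2-[(tert-butyldimethylsilyl)oxy]hept-6-en-4-ol
Product: 38 (2S,4R)-1-azido-2-[(tert-butyldimethylsilyl)oxy]hept-6-en-4-yl carbamate, via trichloroacetyl carbamate 37 (not isolated)
Conditions: Cl3CC(O)NCO, CH2Cl2, 0 °C; then K2CO3, MeOH, 0 °C
Reagents that add atoms: trichloroacetyl isocyanate, O=C=NC(=O)C(Cl)(Cl)Cl
Why: Addition of the only free hydroxyl to the acyl isocyanate and methanolysis of the trichloroacetyl group give the primary carbamate on O4.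

Step 28
Reactants: 38 (2S,4R)-1-azido-2-[(tert-butyldimethylsilyl)oxy]hept-6-en-4-yl carbamate
Product: 39 (2S,4R,6Z)-1-azido-2-[(tert-butyldimethylsilyl)oxy]-7-(4,4,5,5-tetramethyl-1,3,2-dioxaborolan-2-yl)oct-6-en-4-yl carbamate
Conditions: isopropenylboronic acid pinacol ester (3 equiv), second-generation Hoveyda–Grubbs catalyst [RuCl2(H2IMes)(=CH-C6H4-2-O-i-Pr)] (10 mol%), CH2Cl2, 40 °C
Reagents that add atoms: 4,4,5,5-tetramethyl-2-(prop-1-en-2-yl)-1,3,2-dioxaborolane, CC(=C)B1OC(C)(C)C(C)(C)O1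
Why: Cross-metathesis with a 1,1-disubstituted vinylboronate builds the trisubstituted C6=C7 alkene; the isomer with the bulky boronate trans to the chain (Z by priority) is expected to dominate, and a phosphine-free catalyst is used so that no free phosphine reduces the azide.

Step 29
Reactants: 39 (2S,4R,6Z)-1-azido-2-[(tert-butyldimethylsilyl)oxy]-7-(4,4,5,5-tetramethyl-1,3,2-dioxaborolan-2-yl)oct-6-en-4-yl carbamate
Product: 40 (2S,4R,6E)-1-azido-2-[(tert-butyldimethylsilyl)oxy]-7-iodooct-6-en-4-yl carbamate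
Conditions: NaOH (aq), THF, 0 °C; then I2, 0 °C
Reagents that add atoms: iodine, II
Why: Iododeboronation of the hydroxide ate complex, which replaces boron by iodine with retention when base is added before iodine; iodine ends up trans to C5 as the diene requires.

Step 30
Reactants: 40 (2S,4R,6E)-1-azido-2-[(tert-butyldimethylsilyl)oxy]-7-iodooct-6-en-4-yl carbamate
Product: 41 (2S,4R,6E)-1-azido-2-hydroxy-7-iodooct-6-en-4-yl carbamate
Conditions: HF·pyridine, pyridine, THF, 0 °C to rt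
Reagents that add atoms: none
Why: Buffered desilylation before the acid-labile enol-ether amide is present; the non-basic medium should not promote carbamoyl migration from O4 to O2.

Step 31
Reactants: 42 methyl 2-methoxyacrylate
Product: 43 2-methoxyacrylic acid
Conditions: LiOH, THF/H2O, 0 °C to rt; then cold 1 M HCl to pH 3
Reagents that add atoms: lithium hydroxide, [Li+].[OH-]
Why: Ester saponification; brief cold acidification limits hydrolysis of the enol ether.

Step 32
Reactants: 41 (2S,4R,6E)-1-azido-2-hydroxy-7-iodooct-6-en-4-yl carbamate; 43 2-methoxyacrylic acid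
Product: 45 (2S,4R,6E)-2-hydroxy-7-iodo-1-[(2-methoxyprop-2-enoyl)amino]oct-6-en-4-yl carbamate, via amine 44 (not isolated)
Conditions: PMe3, THF/H2O (10:1), rt; evaporate; then 43, EDC·HCl, HOBt, i-Pr2NEt, CH2Cl2/DMF, 0 °C to rt
Reagents that add atoms: none
Why: Staudinger reduction followed by carbodiimide amide coupling; the primary amine should be acylated well before the secondary hydroxyl or the carbamate nitrogen, and the excess phosphine is removed first so that it cannot add to the acrylate.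

Step 33
Reactants: 31 (2S,3R,5S,6R)-6-{[(2S,4S,6R)-4-methoxy-6-[(2S,3E,5E)-4-methylocta-3,5,7-trien-2-yl]oxan-2-yl]methyl}-3,5-dimethyl-2-[(2R,3E)-2-methyl-4-(4,4,5,5-tetramethyl-1,3,2-dioxaborolan-2-yl)but-3-en-1-yl]oxan-3-ol; 45 (2S,4R,6E)-2-hydroxy-7-iodo-1-[(2-methoxyprop-2-enoyl)amino]oct-6-en-4-yl carbamate
Product: 46 (2S,4R,6E,8E,10R)-2-hydroxy-11-[(2S,3R,5S,6R)-3-hydroxy-6-{[(2S,4S,6R)-4-methoxy-6-[(2S,3E,5E)-4-methylocta-3,5,7-trien-2-yl]oxan-2-yl]methyl}-3,5-dimethyloxan-2-yl]-1-[(2-methoxyprop-2-enoyl)amino]-7,10-dimethylundeca-6,8-dien-4-yl carbamate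
Conditions: Pd(dppf)Cl2·CH2Cl2 (10 mol%), Ph3As (20 mol%), Cs2CO3, DMF/H2O, rt, dark
Reagents that add atoms: none
Why: Suzuki–Miyaura coupling of alkenylboronate and alkenyl iodide with retention at both carbons forms the C7–C8 bond and the (6E,8E)-diene; the mild aqueous base at room temperature should leave the carbamate, the amide, the free hydroxyls and the triene untouched, and no protecting group remains to be removed.

## Compound list

1 | methyl (S)-3-hydroxy-2-methylpropanoate | COC(=O)[C@@H](C)CO | starting material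
2 | methyl (S)-3-[(tert-butyldiphenylsilyl)oxy]-2-methylpropanoate | COC(=O)[C@@H](C)CO[Si](c1ccccc1)(c1ccccc1)C(C)(C)C | intermediate
3 | (S)-3-[(tert-butyldiphenylsilyl)oxy]-2-methylpropanal | O=C[C@@H](C)CO[Si](c1ccccc1)(c1ccccc1)C(C)(C)C | intermediate
4 | allylmagnesium bromide | C=CC[Mg]Br | starting material
5 | (2S,3R)-1-[(tert-butyldiphenylsilyl)oxy]-2-methylhex-5-en-3-ol | C=CC[C@@H](O)[C@@H](C)CO[Si](c1ccccc1)(c1ccccc1)C(C)(C)C | intermediate
6 | (2S,3R)-2-methylhex-5-ene-1,3-diol | C=CC[C@@H](O)[C@@H](C)CO | intermediate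
7 | (2R,3R)-1-iodo-2-methylhex-5-en-3-ol | C=CC[C@@H](O)[C@@H](C)CI | intermediate (not isolated)
8 | triethyl{[(4R,5R)-6-iodo-5-methylhex-1-en-4-yl]oxy}silane | C=CC[C@@H](O[Si](CC)(CC)CC)[C@@H](C)CI | intermediate
9 | 2-methyl-1,3-dithiane | CC1SCCCS1 | starting material
10 | triethyl{[(4R,5S)-5-methyl-6-(2-methyl-1,3-dithian-2-yl)hex-1-en-4-yl]oxy}silane | C=CC[C@@H](O[Si](CC)(CC)CC)[C@@H](C)CC1(C)SCCCS1 | intermediate (not isolated)
11 | (2S,3R)-2-methyl-1-(2-methyl-1,3-dithian-2-yl)hex-5-en-3-ol | C=CC[C@@H](O)[C@@H](C)CC1(C)SCCCS1 | intermediate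
12 | ethyl propiolate | CCOC(=O)C#C | starting material
13 | ethyl (2E)-3-{[(4R,5S)-5-methyl-6-(2-methyl-1,3-dithian-2-yl)hex-1-en-4-yl]oxy}prop-2-enoate | CCOC(=O)/C=C/O[C@H](CC=C)[C@@H](C)CC1(C)SCCCS1 | intermediate
14 | ethyl (2E)-3-{[(4R,5S)-5-methyl-7-oxooct-1-en-4-yl]oxy}prop-2-enoate | CCOC(=O)/C=C/O[C@H](CC=C)[C@@H](C)CC(C)=O | intermediate
15 | ethyl 2-[(2S,3R,5S,6R)-3-hydroxy-3,5-dimethyl-6-(prop-2-en-1-yl)oxan-2-yl]acetate | C=CC[C@H]1O[C@@H](CC(=O)OCC)[C@](C)(O)C[C@@H]1C | intermediate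
16 | ethyl 2-[(2S,3R,5S,6R)-3-hydroxy-3,5-dimethyl-6-(1,2,4-trioxolan-3-ylmethyl)oxan-2-yl]acetate (both configurations at the trioxolane carbon) | O1COC(C[C@H]2O[C@@H](CC(=O)OCC)[C@](C)(O)C[C@@H]2C)O1 | intermediate (not isolated)
17 | ethyl 2-[(2S,3R,5S,6R)-3-hydroxy-3,5-dimethyl-6-(2-oxoethyl)oxan-2-yl]acetate | O=CC[C@H]1O[C@@H](CC(=O)OCC)[C@](C)(O)C[C@@H]1C | intermediate
18 | ethyl 2-[(2S,3R,5S,6R)-6-{[(2S,4S,6R)-6-{(2S)-1-[(tert-butyldiphenylsilyl)oxy]propan-2-yl}-4-[(trifluoroacetyl)oxy]oxan-2-yl]methyl}-3-hydroxy-3,5-dimethyloxan-2-yl]acetate | CC(C)(C)[Si](c1ccccc1)(c1ccccc1)OC[C@H](C)[C@H]1C[C@@H](OC(=O)C(F)(F)F)C[C@@H](C[C@H]2O[C@@H](CC(=O)OCC)[C@](C)(O)C[C@@H]2C)O1 | intermediate (not isolated)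
19 | ethyl 2-[(2S,3R,5S,6R)-6-{[(2S,4S,6R)-6-{(2S)-1-[(tert-butyldiphenylsilyl)oxy]propan-2-yl}-4-hydroxyoxan-2-yl]methyl}-3-hydroxy-3,5-dimethyloxan-2-yl]acetate | CC(C)(C)[Si](c1ccccc1)(c1ccccc1)OC[C@H](C)[C@H]1C[C@@H](O)C[C@@H](C[C@H]2O[C@@H](CC(=O)OCC)[C@](C)(O)C[C@@H]2C)O1 | intermediate
20 | ethyl 2-[(2S,3R,5S,6R)-6-{[(2S,4S,6R)-6-{(2S)-1-[(tert-butyldiphenylsilyl)oxy]propan-2-yl}-4-methoxyoxan-2-yl]methyl}-3-hydroxy-3,5-dimethyloxan-2-yl]acetate | CC(C)(C)[Si](c1ccccc1)(c1ccccc1)OC[C@H](C)[C@H]1C[C@@H](OC)C[C@@H](C[C@H]2O[C@@H](CC(=O)OCC)[C@](C)(O)C[C@@H]2C)O1 | intermediate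
21 | 2-[(2S,3R,5S,6R)-6-{[(2S,4S,6R)-6-{(2S)-1-[(tert-butyldiphenylsilyl)oxy]propan-2-yl}-4-methoxyoxan-2-yl]methyl}-3-hydroxy-3,5-dimethyloxan-2-yl]acetaldehyde | CC(C)(C)[Si](c1ccccc1)(c1ccccc1)OC[C@H](C)[C@H]1C[C@@H](OC)C[C@@H](C[C@H]2O[C@@H](CC=O)[C@](C)(O)C[C@@H]2C)O1 | intermediate (not isolated)
22 | ethyl (2E)-4-[(2S,3R,5S,6R)-6-{[(2S,4S,6R)-6-{(2S)-1-[(tert-butyldiphenylsilyl)oxy]propan-2-yl}-4-methoxyoxan-2-yl]methyl}-3-hydroxy-3,5-dimethyloxan-2-yl]but-2-enoate | CC(C)(C)[Si](c1ccccc1)(c1ccccc1)OC[C@H](C)[C@H]1C[C@@H](OC)C[C@@H](C[C@H]2O[C@@H](C/C=C/C(=O)OCC)[C@](C)(O)C[C@@H]2C)O1 | intermediate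
23 | (2S,3R,5S,6R)-6-{[(2S,4S,6R)-6-{(2S)-1-[(tert-butyldiphenylsilyl)oxy]propan-2-yl}-4-methoxyoxan-2-yl]methyl}-2-[(2E)-4-hydroxybut-2-en-1-yl]-3,5-dimethyloxan-3-ol | CC(C)(C)[Si](c1ccccc1)(c1ccccc1)OC[C@H](C)[C@H]1C[C@@H](OC)C[C@@H](C[C@H]2O[C@@H](C/C=C/CO)[C@](C)(O)C[C@@H]2C)O1 | intermediate
24 | (2S,3R,5S,6R)-2-[(2E)-4-bromobut-2-en-1-yl]-6-{[(2S,4S,6R)-6-{(2S)-1-[(tert-butyldiphenylsilyl)oxy]propan-2-yl}-4-methoxyoxan-2-yl]methyl}-3,5-dimethyloxan-3-ol | CC(C)(C)[Si](c1ccccc1)(c1ccccc1)OC[C@H](C)[C@H]1C[C@@H](OC)C[C@@H](C[C@H]2O[C@@H](C/C=C/CBr)[C@](C)(O)C[C@@H]2C)O1 | intermediate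
25 | (2S,3R,5S,6R)-6-{[(2S,4S,6R)-6-{(2S)-1-[(tert-butyldiphenylsilyl)oxy]propan-2-yl}-4-methoxyoxan-2-yl]methyl}-3,5-dimethyl-2-[(2R)-2-methylbut-3-en-1-yl]oxan-3-ol | CC(C)(C)[Si](c1ccccc1)(c1ccccc1)OC[C@H](C)[C@H]1C[C@@H](OC)C[C@@H](C[C@H]2O[C@@H](C[C@@H](C)C=C)[C@](C)(O)C[C@@H]2C)O1 | intermediate
26 | (2S,3R,5S,6R)-6-{[(2S,4S,6R)-6-[(2S)-1-hydroxypropan-2-yl]-4-methoxyoxan-2-yl]methyl}-3,5-dimethyl-2-[(2R)-2-methylbut-3-en-1-yl]oxan-3-ol | OC[C@H](C)[C@H]1C[C@@H](OC)C[C@@H](C[C@H]2O[C@@H](C[C@@H](C)C=C)[C@](C)(O)C[C@@H]2C)O1 | intermediate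
27 | (2S,3R,5S,6R)-6-{[(2S,4S,6R)-4-methoxy-6-[(2R)-1-oxopropan-2-yl]oxan-2-yl]methyl}-3,5-dimethyl-2-[(2R)-2-methylbut-3-en-1-yl]oxan-3-ol | O=C[C@H](C)[C@H]1C[C@@H](OC)C[C@@H](C[C@H]2O[C@@H](C[C@@H](C)C=C)[C@](C)(O)C[C@@H]2C)O1 | intermediate
28 | (2S,3R,5S,6R)-6-{[(2S,4S,6R)-4-methoxy-6-[(2S,3E)-4-methyl-5-oxopent-3-en-2-yl]oxan-2-yl]methyl}-3,5-dimethyl-2-[(2R)-2-methylbut-3-en-1-yl]oxan-3-ol | O=C/C(C)=C/[C@H](C)[C@H]1C[C@@H](OC)C[C@@H](C[C@H]2O[C@@H](C[C@@H](C)C=C)[C@](C)(O)C[C@@H]2C)O1 | intermediate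
29 | (2S,3R,5S,6R)-6-{[(2S,4S,6R)-4-methoxy-6-[(2S,3E)-4-methyl-5-oxopent-3-en-2-yl]oxan-2-yl]methyl}-3,5-dimethyl-2-[(2R,3E)-2-methyl-4-(4,4,5,5-tetramethyl-1,3,2-dioxaborolan-2-yl)but-3-en-1-yl]oxan-3-ol | O=C/C(C)=C/[C@H](C)[C@H]1C[C@@H](OC)C[C@@H](C[C@H]2O[C@@H](C[C@@H](C)/C=C/B3OC(C)(C)C(C)(C)O3)[C@](C)(O)C[C@@H]2C)O1 | intermediate
30 | (2S,3R,5S,6R)-6-{[(2S,4S,6R)-6-[(2S,3E,5E)-6-iodo-4-methylhexa-3,5-dien-2-yl]-4-methoxyoxan-2-yl]methyl}-3,5-dimethyl-2-[(2R,3E)-2-methyl-4-(4,4,5,5-tetramethyl-1,3,2-dioxaborolan-2-yl)but-3-en-1-yl]oxan-3-ol | I/C=C/C(C)=C/[C@H](C)[C@H]1C[C@@H](OC)C[C@@H](C[C@H]2O[C@@H](C[C@@H](C)/C=C/B3OC(C)(C)C(C)(C)O3)[C@](C)(O)C[C@@H]2C)O1 | intermediate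
31 | (2S,3R,5S,6R)-6-{[(2S,4S,6R)-4-methoxy-6-[(2S,3E,5E)-4-methylocta-3,5,7-trien-2-yl]oxan-2-yl]methyl}-3,5-dimethyl-2-[(2R,3E)-2-methyl-4-(4,4,5,5-tetramethyl-1,3,2-dioxaborolan-2-yl)but-3-en-1-yl]oxan-3-ol | C=C/C=C/C(C)=C/[C@H](C)[C@H]1C[C@@H](OC)C[C@@H](C[C@H]2O[C@@H](C[C@@H](C)/C=C/B3OC(C)(C)C(C)(C)O3)[C@](C)(O)C[C@@H]2C)O1 | intermediate
32 | ethyl (S)-4-chloro-3-hydroxybutanoate | CCOC(=O)C[C@H](O)CCl | starting material
33 | ethyl (S)-4-azido-3-hydroxybutanoate | CCOC(=O)C[C@H](O)CN=[N+]=[N-] | intermediate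
34 | ethyl (S)-4-azido-3-[(tert-butyldimethylsilyl)oxy]butanoate | CCOC(=O)C[C@H](O[Si](C)(C)C(C)(C)C)CN=[N+]=[N-] | intermediate
35 | (S)-4-azido-3-[(tert-butyldimethylsilyl)oxy]butanal | O=CC[C@H](O[Si](C)(C)C(C)(C)C)CN=[N+]=[N-] | intermediate
36 | (2S,4R)-1-azido-2-[(tert-butyldimethylsilyl)oxy]hept-6-en-4-ol | C=CC[C@H](C[C@H](O[Si](C)(C)C(C)(C)C)CN=[N+]=[N-])O | intermediate
37 | (2S,4R)-1-azido-2-[(tert-butyldimethylsilyl)oxy]hept-6-en-4-yl (trichloroacetyl)carbamate | C=CC[C@H](C[C@H](O[Si](C)(C)C(C)(C)C)CN=[N+]=[N-])OC(=O)NC(=O)C(Cl)(Cl)Cl | intermediate (not isolated)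
38 | (2S,4R)-1-azido-2-[(tert-butyldimethylsilyl)oxy]hept-6-en-4-yl carbamate | C=CC[C@H](C[C@H](O[Si](C)(C)C(C)(C)C)CN=[N+]=[N-])OC(N)=O | intermediate
39 | (2S,4R,6Z)-1-azido-2-[(tert-butyldimethylsilyl)oxy]-7-(4,4,5,5-tetramethyl-1,3,2-dioxaborolan-2-yl)oct-6-en-4-yl carbamate | C/C(B1OC(C)(C)C(C)(C)O1)=C\C[C@H](C[C@H](O[Si](C)(C)C(C)(C)C)CN=[N+]=[N-])OC(N)=O | intermediate
40 | (2S,4R,6E)-1-azido-2-[(tert-butyldimethylsilyl)oxy]-7-iodooct-6-en-4-yl carbamate | C/C(I)=C\C[C@H](C[C@H](O[Si](C)(C)C(C)(C)C)CN=[N+]=[N-])OC(N)=O | intermediate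
41 | (2S,4R,6E)-1-azido-2-hydroxy-7-iodooct-6-en-4-yl carbamate | C/C(I)=C\C[C@H](C[C@H](O)CN=[N+]=[N-])OC(N)=O | intermediate
42 | methyl 2-methoxyacrylate | COC(=C)C(=O)OC | starting material
43 | 2-methoxyacrylic acid | COC(=C)C(=O)O | intermediate
44 | (2S,4R,6E)-1-amino-2-hydroxy-7-iodooct-6-en-4-yl carbamate | C/C(I)=C\C[C@H](C[C@H](O)CN)OC(N)=O | intermediate (not isolated)
45 | (2S,4R,6E)-2-hydroxy-7-iodo-1-[(2-methoxyprop-2-enoyl)amino]oct-6-en-4-yl carbamate | C/C(I)=C\C[C@H](C[C@H](O)CNC(=O)C(=C)OC)OC(N)=O | intermediate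
46 | (2S,4R,6E,8E,10R)-2-hydroxy-11-[(2S,3R,5S,6R)-3-hydroxy-6-{[(2S,4S,6R)-4-methoxy-6-[(2S,3E,5E)-4-methylocta-3,5,7-trien-2-yl]oxan-2-yl]methyl}-3,5-dimethyloxan-2-yl]-1-[(2-methoxyprop-2-enoyl)amino]-7,10-dimethylundeca-6,8-dien-4-yl carbamate | C=C/C=C/C(C)=C/[C@H](C)[C@H]1C[C@@H](OC)C[C@@H](C[C@H]2O[C@@H](C[C@@H](C)/C=C/C(C)=C/C[C@H](C[C@H](O)CNC(=O)C(=C)OC)OC(N)=O)[C@](C)(O)C[C@@H]2C)O1 | target

## Step count and least certain steps

Total step count: 33. Longest linear sequence: 23 steps (steps 1–22 and 33).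

Step 9 (key step). The most likely failure is that the samarium ketyl of the methyl ketone, which forms less readily and adds more slowly than an aldehyde ketyl, is reduced on to the secondary alcohol or dimerises before it cyclises; loosened chelation would also erode the facial selectivity at C13. The fallback sets out from 8 and comes back at 15; it closes ring B with the aldehyde, the best-documented substrate class, and adds the methyl group afterwards. 8 is alkylated with 2-lithio-1,3-dithiane in place of 9, and the crude triethyl{[(4R,5S)-6-(1,3-dithian-2-yl)-5-methylhex-1-en-4-yl]oxy}silane F1 is desilylated in the acidic work-up to (2S,3R)-1-(1,3-dithian-2-yl)-2-methylhex-5-en-3-ol F2. Ethyl propiolate and N-methylmorpholine give ethyl (2E)-3-{[(4R,5S)-6-(1,3-dithian-2-yl)-5-methylhex-1-en-4-yl]oxy}prop-2-enoate F3, and MeI/CaCO3 gives ethyl (2E)-3-{[(4R,5S)-5-methyl-7-oxohept-1-en-4-yl]oxy}prop-2-enoate F4. SmI2/MeOH should cyclise F4 to ethyl 2-[(2S,3R,5S,6R)-3-hydroxy-5-methyl-6-(prop-2-en-1-yl)oxan-2-yl]acetate F5. Dess–Martin oxidation gives ethyl 2-[(2S,5S,6R)-5-methyl-3-oxo-6-(prop-2-en-1-yl)oxan-2-yl]acetate F6, and excess Me3Al in toluene at −78 °C should deliver methyl axially to the ketone, in preference to the ester, to give 15.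

Step 11. The oxocarbenium ion may equilibrate by 2-oxonia-Cope rearrangement (allyl transfer) faster than it cyclises, which would scramble the two partners and erode C22; the strong acid may also ionise the tertiary C13 alcohol. The fallback sets out from 3 and 17 and comes back at 19; it replaces the cationic union by a catalysed cycloaddition. Wittig reaction of 3 with 1-(triphenylphosphoranylidene)propan-2-one gives (3E,5R)-6-[(tert-butyldiphenylsilyl)oxy]-5-methylhex-3-en-2-one F7, and Et3SiOTf/Et3N gives tert-butyl{[(2R,3E)-2-methyl-5-[(triethylsilyl)oxy]hexa-3,5-dien-1-yl]oxy}diphenylsilane F8. Hetero-Diels–Alder reaction of F8 with 17 under a chiral tridentate Schiff-base chromium chloride catalyst (trivalent chromium) should give the 2,6-cis cycloadduct ethyl 2-[(2S,3R,5S,6R)-6-{[6-{(2S)-1-[(tert-butyldiphenylsilyl)oxy]propan-2-yl}-4-[(triethylsilyl)oxy]-3,6-dihydro-2H-pyran-2-yl]methyl}-3-hydroxy-3,5-dimethyloxan-2-yl]acetate F9 (ring-A centres as in 19). PPTS/MeOH unmasks the ketone ethyl 2-[(2S,3R,5S,6R)-6-{[6-{(2S)-1-[(tert-butyldiphenylsilyl)oxy]propan-2-yl}-4-oxooxan-2-yl]methyl}-3-hydroxy-3,5-dimethyloxan-2-yl]acetate F10, and NaBH4 (axial hydride delivery, equatorial alcohol) gives 19.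

Step 16. Linear SN2 substitution may compete with the SN2′ path, or the facial selectivity may be poor, because the magnesium alkoxide at O13 and the ring oxygens can bind copper and override the ligand. The fallback sets out from 20 and comes back at 25; it sets C10 by carbometalation of an alkene instead of allylic substitution. 20 is reduced to 21 as in step 13 and methylenated (Ph3P=CH2) to (2S,3R,5S,6R)-6-{[(2S,4S,6R)-6-{(2S)-1-[(tert-butyldiphenylsilyl)oxy]propan-2-yl}-4-methoxyoxan-2-yl]methyl}-3,5-dimethyl-2-(prop-2-en-1-yl)oxan-3-ol F11. Zirconium-catalysed asymmetric carboalumination (Me3Al, (−)-bis(1-neomenthylindenyl)zirconium dichloride, then O2) should give (2S,3R,5S,6R)-6-{[(2S,4S,6R)-6-{(2S)-1-[(tert-butyldiphenylsilyl)oxy]propan-2-yl}-4-methoxyoxan-2-yl]methyl}-2-[(2R)-3-hydroxy-2-methylpropyl]-3,5-dimethyloxan-3-ol F12. Dess–Martin oxidation gives (2R)-3-[(2S,3R,5S,6R)-6-{[(2S,4S,6R)-6-{(2S)-1-[(tert-butyldiphenylsilyl)oxy]propan-2-yl}-4-methoxyoxan-2-yl]methyl}-3-hydroxy-3,5-dimethyloxan-2-yl]-2-methylpropanal F13, and a second methylenation with salt-free Ph3P=CH2 at low temperature gives 25.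

Step 21. The iodo-olefination of a conjugated, α-branched enal may lose E-selectivity, and the long exposure to excess CrCl2 may lead to partial reduction or isomerisation of the iododiene. The fallback sets out from 27 and comes back at 31; it builds the trisubstituted alkene by two stereospecific couplings on a 1,1-dibromoalkene instead of two olefinations. 27 is converted with CBr4/PPh3/Zn into (2S,3R,5S,6R)-6-{[(2S,4S,6R)-6-[(2S)-4,4-dibromobut-3-en-2-yl]-4-methoxyoxan-2-yl]methyl}-3,5-dimethyl-2-[(2R)-2-methylbut-3-en-1-yl]oxan-3-ol F14. Cross-metathesis with vinylboronic acid pinacol ester as in step 20 gives (2S,3R,5S,6R)-6-{[(2S,4S,6R)-6-[(2S)-4,4-dibromobut-3-en-2-yl]-4-methoxyoxan-2-yl]methyl}-3,5-dimethyl-2-[(2R,3E)-2-methyl-4-(4,4,5,5-tetramethyl-1,3,2-dioxaborolan-2-yl)but-3-en-1-yl]oxan-3-ol F15. A Stille coupling selective for the bromine trans to C23 (Pd2(dba)3, tri(2-furyl)phosphine, toluene) with (E)-tributyl(buta-1,3-dien-1-yl)stannane F16, itself made by one Stille coupling of (E)-1,2-bis(tributylstannyl)ethene with vinyl bromide, should give (2S,3R,5S,6R)-6-{[(2S,4S,6R)-6-[(2S,3Z,5E)-4-bromoocta-3,5,7-trien-2-yl]-4-methoxyoxan-2-yl]methyl}-3,5-dimethyl-2-[(2R,3E)-2-methyl-4-(4,4,5,5-tetramethyl-1,3,2-dioxaborolan-2-yl)but-3-en-1-yl]oxan-3-ol F17. Negishi methylation with retention (Me2Zn, Pd(t-Bu3P)2, THF) then gives 31.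

## Further compounds

F1 | step 9 | triethyl{[(4R,5S)-6-(1,3-dithian-2-yl)-5-methylhex-1-en-4-yl]oxy}silane | C=CC[C@@H](O[Si](CC)(CC)CC)[C@@H](C)CC1SCCCS1
F2 | step 9 | (2S,3R)-1-(1,3-dithian-2-yl)-2-methylhex-5-en-3-ol | C=CC[C@@H](O)[C@@H](C)CC1SCCCS1
F3 | step 9 | ethyl (2E)-3-{[(4R,5S)-6-(1,3-dithian-2-yl)-5-methylhex-1-en-4-yl]oxy}prop-2-enoate | CCOC(=O)/C=C/O[C@H](CC=C)[C@@H](C)CC1SCCCS1
F4 | step 9 | ethyl (2E)-3-{[(4R,5S)-5-methyl-7-oxohept-1-en-4-yl]oxy}prop-2-enoate | CCOC(=O)/C=C/O[C@H](CC=C)[C@@H](C)CC=O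
F5 | step 9 | ethyl 2-[(2S,3R,5S,6R)-3-hydroxy-5-methyl-6-(prop-2-en-1-yl)oxan-2-yl]acetate | C=CC[C@H]1O[C@@H](CC(=O)OCC)[C@H](O)C[C@@H]1C
F6 | step 9 | ethyl 2-[(2S,5S,6R)-5-methyl-3-oxo-6-(prop-2-en-1-yl)oxan-2-yl]acetate | C=CC[C@H]1O[C@@H](CC(=O)OCC)C(=O)C[C@@H]1C
F7 | step 11 | (3E,5R)-6-[(tert-butyldiphenylsilyl)oxy]-5-methylhex-3-en-2-one | CC(=O)/C=C/[C@@H](C)CO[Si](c1ccccc1)(c1ccccc1)C(C)(C)C
F8 | step 11 | tert-butyl{[(2R,3E)-2-methyl-5-[(triethylsilyl)oxy]hexa-3,5-dien-1-yl]oxy}diphenylsilane | C=C(O[Si](CC)(CC)CC)/C=C/[C@@H](C)CO[Si](c1ccccc1)(c1ccccc1)C(C)(C)C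
F9 | step 11 | ethyl 2-[(2S,3R,5S,6R)-6-{[6-{(2S)-1-[(tert-butyldiphenylsilyl)oxy]propan-2-yl}-4-[(triethylsilyl)oxy]-3,6-dihydro-2H-pyran-2-yl]methyl}-3-hydroxy-3,5-dimethyloxan-2-yl]acetate (ring-A centres as in 19) | CC(C)(C)[Si](c1ccccc1)(c1ccccc1)OC[C@H](C)[C@H]1C=C(O[Si](CC)(CC)CC)C[C@@H](C[C@H]2O[C@@H](CC(=O)OCC)[C@](C)(O)C[C@@H]2C)O1
F10 | step 11 | ethyl 2-[(2S,3R,5S,6R)-6-{[6-{(2S)-1-[(tert-butyldiphenylsilyl)oxy]propan-2-yl}-4-oxooxan-2-yl]methyl}-3-hydroxy-3,5-dimethyloxan-2-yl]acetate (ring-A centres as in 19) | CC(C)(C)[Si](c1ccccc1)(c1ccccc1)OC[C@H](C)[C@H]1CC(=O)C[C@@H](C[C@H]2O[C@@H](CC(=O)OCC)[C@](C)(O)C[C@@H]2C)O1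
F11 | step 16 | (2S,3R,5S,6R)-6-{[(2S,4S,6R)-6-{(2S)-1-[(tert-butyldiphenylsilyl)oxy]propan-2-yl}-4-methoxyoxan-2-yl]methyl}-3,5-dimethyl-2-(prop-2-en-1-yl)oxan-3-ol | CC(C)(C)[Si](c1ccccc1)(c1ccccc1)OC[C@H](C)[C@H]1C[C@@H](OC)C[C@@H](C[C@H]2O[C@@H](CC=C)[C@](C)(O)C[C@@H]2C)O1
F12 | step 16 | (2S,3R,5S,6R)-6-{[(2S,4S,6R)-6-{(2S)-1-[(tert-butyldiphenylsilyl)oxy]propan-2-yl}-4-methoxyoxan-2-yl]methyl}-2-[(2R)-3-hydroxy-2-methylpropyl]-3,5-dimethyloxan-3-ol | CC(C)(C)[Si](c1ccccc1)(c1ccccc1)OC[C@H](C)[C@H]1C[C@@H](OC)C[C@@H](C[C@H]2O[C@@H](C[C@@H](C)CO)[C@](C)(O)C[C@@H]2C)O1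
F13 | step 16 | (2R)-3-[(2S,3R,5S,6R)-6-{[(2S,4S,6R)-6-{(2S)-1-[(tert-butyldiphenylsilyl)oxy]propan-2-yl}-4-methoxyoxan-2-yl]methyl}-3-hydroxy-3,5-dimethyloxan-2-yl]-2-methylpropanal | CC(C)(C)[Si](c1ccccc1)(c1ccccc1)OC[C@H](C)[C@H]1C[C@@H](OC)C[C@@H](C[C@H]2O[C@@H](C[C@@H](C)C=O)[C@](C)(O)C[C@@H]2C)O1
F14 | step 21 | (2S,3R,5S,6R)-6-{[(2S,4S,6R)-6-[(2S)-4,4-dibromobut-3-en-2-yl]-4-methoxyoxan-2-yl]methyl}-3,5-dimethyl-2-[(2R)-2-methylbut-3-en-1-yl]oxan-3-ol | BrC(Br)=C[C@H](C)[C@H]1C[C@@H](OC)C[C@@H](C[C@H]2O[C@@H](C[C@@H](C)C=C)[C@](C)(O)C[C@@H]2C)O1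
F15 | step 21 | (2S,3R,5S,6R)-6-{[(2S,4S,6R)-6-[(2S)-4,4-dibromobut-3-en-2-yl]-4-methoxyoxan-2-yl]methyl}-3,5-dimethyl-2-[(2R,3E)-2-methyl-4-(4,4,5,5-tetramethyl-1,3,2-dioxaborolan-2-yl)but-3-en-1-yl]oxan-3-ol | BrC(Br)=C[C@H](C)[C@H]1C[C@@H](OC)C[C@@H](C[C@H]2O[C@@H](C[C@@H](C)/C=C/B3OC(C)(C)C(C)(C)O3)[C@](C)(O)C[C@@H]2C)O1
F16 | step 21 | (E)-tributyl(buta-1,3-dien-1-yl)stannane | C=C/C=C/[Sn](CCCC)(CCCC)CCCC
F17 | step 21 | (2S,3R,5S,6R)-6-{[(2S,4S,6R)-6-[(2S,3Z,5E)-4-bromoocta-3,5,7-trien-2-yl]-4-methoxyoxan-2-yl]methyl}-3,5-dimethyl-2-[(2R,3E)-2-methyl-4-(4,4,5,5-tetramethyl-1,3,2-dioxaborolan-2-yl)but-3-en-1-yl]oxan-3-ol | C=C/C=C/C(Br)=C/[C@H](C)[C@H]1C[C@@H](OC)C[C@@H](C[C@H]2O[C@@H](C[C@@H](C)/C=C/B3OC(C)(C)C(C)(C)O3)[C@](C)(O)C[C@@H]2C)O1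
A1 | alternative 1 | C20 dithioketal of the C14–C24 chain (O14 TBDPS, O16 triethylsilyl, free 18-hydroxyl, O22 TBS, O24 PMB) | CC(C)(C)[Si](c1ccccc1)(c1ccccc1)OC[C@H](C)[C@H](O[Si](CC)(CC)CC)C[C@@H](O)CC2(SCCCS2)C[C@@H](O[Si](C)(C)C(C)(C)C)[C@@H](C)COCc3ccc(OC)cc3
A2 | alternative 1 | 2-(tert-butyldimethylsilyl)-1,3-dithiane | CC(C)(C)[Si](C)(C)C1SCCCS1
A3 | alternative 1 | tert-butyl{[(2S,3R)-2-methyl-4-[(2R)-oxiran-2-yl]-3-[(triethylsilyl)oxy]butyl]oxy}diphenylsilane | CC(C)(C)[Si](c1ccccc1)(c1ccccc1)OC[C@H](C)[C@H](O[Si](CC)(CC)CC)C[C@@H]1CO1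
A4 | alternative 1 | (2S)-2-{(2S)-1-[(4-methoxybenzyl)oxy]propan-2-yl}oxirane | C1O[C@H]1[C@@H](C)COCc2ccc(OC)cc2
A5 | alternative 2 | (2S)-2-[(2R)-3-(benzyloxy)-2-methylpropyl]-6-{2-[(tert-butyldiphenylsilyl)oxy]ethyl}-6-hydroxy-2H-pyran-3(6H)-one (both anomers at C16) | CC(C)(C)[Si](c1ccccc1)(c1ccccc1)OCCC2(O)C=CC(=O)[C@@H](O2)C[C@@H](C)COCc3ccccc3
A6 | alternative 2 | (1S,3R)-4-(benzyloxy)-1-(5-{2-[(tert-butyldiphenylsilyl)oxy]ethyl}furan-2-yl)-3-methylbutan-1-ol | CC(C)(C)[Si](c1ccccc1)(c1ccccc1)OCCc2ccc(o2)[C@@H](O)C[C@@H](C)COCc3ccccc3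
A7 | alternative 3 | ring A enol triethylsilyl ether joined to ring B (C9–C24; O24 TBS, O13 triethylsilyl, O9 PMB) | CC(C)(C)[Si](C)(C)OC[C@H](C)[C@H]1CC(O[Si](CC)(CC)CC)=C[C@@H](C[C@H]2O[C@@H](C[C@@H](C)COCc3ccc(OC)cc3)[C@](C)(O[Si](CC)(CC)CC)C[C@@H]2C)O1
A8 | alternative 3 | (2S)-3-[(tert-butyldimethylsilyl)oxy]-2-methylpropanal | O=C[C@@H](C)CO[Si](C)(C)C(C)(C)C
A9 | alternative 3 | ring B (E)-2-(triethylsilyloxy)diene (C9–C21; O13 triethylsilyl, O9 PMB) | C=C(O[Si](CC)(CC)CC)/C=C/C[C@H]2O[C@@H](C[C@@H](C)COCc3ccc(OC)cc3)[C@](C)(O[Si](CC)(CC)CC)C[C@@H]2C
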